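**Retrosynthetic overview**
- The strategy rests on ring A, a fully substituted phloroglucinol ring: O1, C5–OH and C7–OH are three different oxygens, C6 and C8 carry two different benzyl arms, and C4a carries the acyl carbon. The ring is therefore built de novo, not by substituting phloroglucinol.
- Key disconnection: ring A from cyclobutenone 7 (supplies C8a=O, C4a, C5–OEt, C6 and the salicyl arm) and siloxyalkyne 21 (supplies C7–OSi, C8 and the three-ring arm); bonds C8a–C8, C6–C7 and C4a–C8a.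
- Ring C: O1–C2 by Mitsunobu inversion of an (R)-β-hydroxy ester, then C4–C4a by Friedel–Crafts acylation at the only free ring-A carbon.
- Arms: diarylmethane bonds by benzylzinc Negishi couplings; the ynol ether by ester-to-ynolate homologation; the cyclobutenone by ynol ether/dichloroketene [2+2] and dechlorination.
- Ring order: the arm arenes and the C2 phenyl are bought; ring A (step 13); ring C (step 16); deprotection last.

Key step: step 13

Remark: the four arm phenols are carried as benzyl ethers, which tolerate the acidic ring-C closure and leave in the same boron trichloride treatment that de-ethylates C5–O.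
Short forms in names: "BnO-benzyl" = 2-(benzyloxy)benzyl; "arm" = 2-(benzyloxy)-5-{2-(benzyloxy)-5-[2-(benzyloxy)benzyl]benzyl}benzyl, the protected three-ring chain attached through its CH2.

**Route**

Step 1
Reactants: 1 2-(benzyloxy)benzyl alcohol
Product: 2 2-(benzyloxy)benzyl bromide
Conditions: PBr3, Et2O, 0 °C
Reagents that add atoms: phosphorus tribromide, BrP(Br)Br
Why: Bromination of a primary benzylic alcohol through its phosphite ester (SN2), under which the aryl benzyl ether is inert.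

Step 2
Reactants: 3 ethoxyacetylene; 2 2-(benzyloxy)benzyl bromide
Product: 5 1-(benzyloxy)-2-(3-ethoxyprop-2-yn-1-yl)benzene, via lithium ethoxyacetylide 4 (not isolated)
Conditions: n-BuLi, THF, −78 °C; then 2, DMPU, −78 → 0 °C
Reagents that add atoms: none
Why: SN2 alkylation of a lithium alkoxyacetylide with a reactive benzylic bromide in a dipolar co-solvent should give the 1-ethoxy-1-alkyne.

Step 3
Reactants: 5 1-(benzyloxy)-2-(3-ethoxyprop-2-yn-1-yl)benzene
Product: 6 2-(BnO-benzyl)-4,4-dichloro-3-ethoxycyclobut-2-en-1-one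
Conditions: Cl3CCOCl, Zn–Cu, Et2O/DME, 0 °C → rt
Reagents that add atoms: trichloroacetyl chloride, ClC(=O)C(Cl)(Cl)Cl
Why: Ketene–alkyne [2+2] cycloaddition of dichloroketene with the electron-rich ynol ether, in which the ketene carbonyl carbon bonds to the alkyne carbon β to oxygen, so the benzyl group ends at C2 and the ethoxy group at C3; DME sequesters the zinc chloride.

Step 4
Reactants: 6 2-(BnO-benzyl)-4,4-dichloro-3-ethoxycyclobut-2-en-1-one
Product: 7 2-(BnO-benzyl)-3-ethoxycyclobut-2-en-1-one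
Conditions: Zn, AcOH, TMEDA, EtOH, 0 °C → rt
Reagents that add atoms: none
Why: Reductive dechlorination of the α,α-dichloroketone by zinc through zinc enolates, the standard second stage of the dichloroketene route to cyclobutenones, should leave the vinylogous ester and the benzyl ether intact.

Step 5
Reactants: 8 methyl 5-bromo-2-hydroxybenzoate
Product: 9 methyl 2-(benzyloxy)-5-bromobenzoate
Conditions: BnBr, K2CO3, DMF, 60 °C
Reagents that add atoms: benzyl bromide, BrCc1ccccc1
Why: Williamson O-benzylation of the phenoxide.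

Step 6
Reactants: 2 2-(benzyloxy)benzyl bromide; 9 methyl 2-(benzyloxy)-5-bromobenzoate
Product: 11 methyl 2-(benzyloxy)-5-(BnO-benzyl)benzoate, via [2-(benzyloxy)benzyl]zinc bromide 10 (not isolated)
Conditions: Zn dust (TMSCl-activated), THF, 0 °C; then 9, Pd(OAc)2 (2 mol%), SPhos (4 mol%), THF, rt → 50 °C
Reagents that add atoms: none
Why: Negishi sp3–sp2 coupling of a benzylic zinc bromide with an aryl bromide forms the diarylmethane bond and tolerates the ester.

Step 7
Reactants: 11 methyl 2-(benzyloxy)-5-(BnO-benzyl)benzoate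
Product: 12 [2-(benzyloxy)-5-(BnO-benzyl)phenyl]methanol
Conditions: LiAlH4, THF, 0 °C
Reagents that add atoms: none
Why: Hydride reduction of the benzoate to the benzylic alcohol, with benzyl ethers and the diarylmethane unaffected.

Step 8
Reactants: 12 [2-(benzyloxy)-5-(BnO-benzyl)phenyl]methanol
Product: 13 1-(benzyloxy)-4-(BnO-benzyl)-2-(bromomethyl)benzene
Conditions: PBr3, CH2Cl2, 0 °C; used without storage
Reagents that add atoms: phosphorus tribromide, BrP(Br)Br
Why: Bromination of the benzylic alcohol as in step 1, with the electron-rich bromide taken on at once to avoid self-alkylation.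

Step 9
Reactants: 14 methyl 2-(2-hydroxyphenyl)acetate
Product: 15 methyl 2-(5-bromo-2-hydroxyphenyl)acetate
Conditions: NBS, MeCN, 0 °C → rt
Reagents that add atoms: N-bromosuccinimide, O=C1CCC(=O)N1Br
Why: Electrophilic aromatic bromination of a phenol in acetonitrile should go para to the hydroxyl, which is the position needed for the later coupling.

Step 10
Reactants: 15 methyl 2-(5-bromo-2-hydroxyphenyl)acetate
Product: 16 methyl 2-[2-(benzyloxy)-5-bromophenyl]acetate
Conditions: BnBr, K2CO3, acetone, reflux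
Reagents that add atoms: benzyl bromide, BrCc1ccccc1
Why: Williamson O-benzylation, in which the phenoxide is alkylated faster than it lactonises onto the ester.

Step 11
Reactants: 13 1-(benzyloxy)-4-(BnO-benzyl)-2-(bromomethyl)benzene; 16 methyl 2-[2-(benzyloxy)-5-bromophenyl]acetate
Product: 18 methyl 2-[2-(benzyloxy)-5-{2-(benzyloxy)-5-[2-(benzyloxy)benzyl]benzyl}phenyl]acetate (arm–CO2Me), via {2-(benzyloxy)-5-[2-(benzyloxy)benzyl]benzyl}zinc bromide 17 (not isolated)
Conditions: Zn dust (TMSCl-activated), THF, 0 °C; then 16, Pd(OAc)2 (2 mol%), SPhos (4 mol%), THF, rt → 50 °C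
Reagents that add atoms: none
Why: A second Negishi benzylzinc–aryl bromide coupling completes the three-ring chain, and the organozinc is not basic enough to enolise the arylacetate.

Step 12
Reactants: 18 arm–CO2Me
Product: 21 triisopropylsilyl ynol ether arm–C≡C–OSi(i-Pr)3, via lithium dibromoenolate 19 (not isolated), via lithium ynolate 20 (not isolated)
Conditions: CH2Br2, LiTMP, THF, −78 °C; 18; LiHMDS; n-BuLi, −78 → 0 °C; TIPSCl, 0 °C → rt
Reagents that add atoms: dibromomethane, BrCBr; triisopropylsilyl chloride, CC(C)[Si](Cl)(C(C)C)C(C)C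
Why: Kowalski ester homologation, in which dibromomethyllithium adds to the ester, the dibromoketone enolate undergoes bromine–lithium exchange and 1,2-shift to the ynolate, and the bulky silyl chloride silylates the ynolate on oxygen.

Step 13
Reactants: 7 2-(BnO-benzyl)-3-ethoxycyclobut-2-en-1-one; 21 triisopropylsilyl ynol ether arm–C≡C–OSi(i-Pr)3
Product: 26 2-(arm)-4-(BnO-benzyl)-5-ethoxy-3-(triisopropylsilyloxy)phenol, via vinylketene 22 (not isolated), via 4-vinylcyclobutenone 23 (not isolated), via dienylketene 24 (not isolated), via cyclohexa-2,4-dienone 25 (not isolated)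
Conditions: 7 (1.3 equiv, slow addition), toluene, 110 °C, then 135 °C, sealed tube
Reagents that add atoms: none
Why: Thermal 4π opening of 7 gives vinylketene 22, whose ketene carbon (future C8a) is attacked by the alkyne carbon of 21 that bears the arm in a [2+2] cycloaddition to 23 (bonds C8a–C8 and C6–C7), and 23 opens again to dienylketene 24, which closes to 25 and tautomerises to the phenol. The closest known reaction is the Danheiser benzannulation of cyclobutenones with siloxyalkynes, and the opening of 3-alkoxycyclobutenones to vinylketenes is known from squarate-derived ring expansions. Ring A is the only ring that remains, closed by a 6π electrocyclisation of the ketene-terminated triene that re-forms C4a–C8a. No stereocentre is formed. The step needs a single regiochemical outcome of the [2+2] event, and the polarity match between the electrophilic ketene carbon and the nucleophilic alkyne carbon β to oxygen should secure it, so the ketene oxygen becomes the free O1–H between C8 and unsubstituted C4a, the alkyne oxygen the C7 silyl ether between the two arms, and the ethoxy group sits at C5. Slow addition keeps the ketene concentration low so that acylation of the product phenol should not compete, and the neutral medium leaves the benzyl ethers untouched.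

Step 14
Reactants: 26 2-(arm)-4-(BnO-benzyl)-5-ethoxy-3-(triisopropylsilyloxy)phenol; 27 ethyl (3R)-3-hydroxy-3-phenylpropanoate
Product: 28 ethyl (3S)-3-[2-(arm)-4-(BnO-benzyl)-5-ethoxy-3-(triisopropylsilyloxy)phenoxy]-3-phenylpropanoate
Conditions: PPh3, DIAD, toluene, 0 °C → rt
Reagents that add atoms: none
Why: Mitsunobu etherification of the only free phenol, in which SN2 displacement of the oxyphosphonium inverts the R carbinol to the S aryl ether that becomes C2.

Step 15
Reactants: 28 ethyl (3S)-3-aryloxy-3-phenylpropanoate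
Product: 29 (3S)-3-[2-(arm)-4-(BnO-benzyl)-5-ethoxy-3-(triisopropylsilyloxy)phenoxy]-3-phenylpropanoic acid
Conditions: LiOH, THF/MeOH/H2O, 0 °C → rt; cold dilute HCl to pH 4
Reagents that add atoms: lithium hydroxide, [Li+].[OH-]
Why: Saponification of the ethyl ester at low temperature should outrun enolate formation, so the β-aryloxy group is not eliminated and the stereocentre is kept.

Step 16
Reactants: 29 (3S)-3-aryloxy-3-phenylpropanoic acid
Product: 31 (2S)-8-(arm)-6-(BnO-benzyl)-5-ethoxy-2-phenyl-7-(triisopropylsilyloxy)chroman-4-one, via mixed trifluoroacetic anhydride 30 (not isolated)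
Conditions: TFAA, CH2Cl2, 0 °C → rt
Reagents that add atoms: none
Why: Intramolecular Friedel–Crafts acylation through the mixed anhydride closes ring C at C4a, the only free ring-A carbon and ortho/para to all three oxygens, under conditions that benzyl and silyl ethers tolerate and that do not touch C2.

Step 17
Reactants: 31 (2S)-8-(arm)-6-(BnO-benzyl)-5-ethoxy-2-phenyl-7-(triisopropylsilyloxy)chroman-4-one
Product: 32 (2S)-8-(arm)-6-(BnO-benzyl)-5-ethoxy-7-hydroxy-2-phenylchroman-4-one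
Conditions: TBAF, AcOH, THF, 0 °C
Reagents that add atoms: none
Why: Fluoride cleavage of the aryl silyl ether, now a vinylogous silyl ester para to C4=O, with acetic acid buffering so that the flavanone does not open by retro-oxa-Michael reaction.

Step 18
Reactants: 32 (2S)-8-(arm)-6-(BnO-benzyl)-5-ethoxy-7-hydroxy-2-phenylchroman-4-one
Product: 33 sarmentosumin A
Conditions: BCl3 (excess), pentamethylbenzene, CH2Cl2, −78 °C → 0 °C, then rt; MeOH quench
Reagents that add atoms: none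
Why: Lewis acid dealkylation, in which boron trichloride cleaves the four aryl benzyl ethers at low temperature with pentamethylbenzene trapping the benzyl cations, and chelation between C4=O and C5–O directs removal of the peri ethyl group on warming.

**Compound list**
1 | 2-(benzyloxy)benzyl alcohol | OCc1ccccc1OCc1ccccc1 | starting material
2 | 2-(benzyloxy)benzyl bromide | BrCc1ccccc1OCc1ccccc1 | intermediate
3 | ethoxyacetylene | C#COCC | starting material
4 | lithium ethoxyacetylide | [Li]C#COCC | intermediate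
5 | 1-(benzyloxy)-2-(3-ethoxyprop-2-yn-1-yl)benzene | CCOC#CCc1ccccc1OCc1ccccc1 | intermediate
6 | 2-(BnO-benzyl)-4,4-dichloro-3-ethoxycyclobut-2-en-1-one | O=C1C(Cl)(Cl)C(OCC)=C1Cc1ccccc1OCc1ccccc1 | intermediate
7 | 2-(BnO-benzyl)-3-ethoxycyclobut-2-en-1-one | O=C1CC(OCC)=C1Cc1ccccc1OCc1ccccc1 | intermediate
8 | methyl 5-bromo-2-hydroxybenzoate | COC(=O)c1cc(Br)ccc1O | starting material
9 | methyl 2-(benzyloxy)-5-bromobenzoate | COC(=O)c1cc(Br)ccc1OCc1ccccc1 | intermediate
10 | [2-(benzyloxy)benzyl]zinc bromide | Br[Zn]Cc1ccccc1OCc1ccccc1 | intermediate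
11 | methyl 2-(benzyloxy)-5-(BnO-benzyl)benzoate | COC(=O)c1cc(Cc2ccccc2OCc2ccccc2)ccc1OCc1ccccc1 | intermediate
12 | [2-(benzyloxy)-5-(BnO-benzyl)phenyl]methanol | OCc1cc(Cc2ccccc2OCc2ccccc2)ccc1OCc1ccccc1 | intermediate
13 | 1-(benzyloxy)-4-(BnO-benzyl)-2-(bromomethyl)benzene | BrCc1cc(Cc2ccccc2OCc2ccccc2)ccc1OCc1ccccc1 | intermediate
14 | methyl 2-(2-hydroxyphenyl)acetate | COC(=O)Cc1ccccc1O | starting material
15 | methyl 2-(5-bromo-2-hydroxyphenyl)acetate | COC(=O)Cc1cc(Br)ccc1O | intermediate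
16 | methyl 2-[2-(benzyloxy)-5-bromophenyl]acetate | COC(=O)Cc1cc(Br)ccc1OCc1ccccc1 | intermediate
17 | {2-(benzyloxy)-5-[2-(benzyloxy)benzyl]benzyl}zinc bromide | Br[Zn]Cc1cc(Cc2ccccc2OCc2ccccc2)ccc1OCc1ccccc1 | intermediate
18 | methyl 2-[2-(benzyloxy)-5-{2-(benzyloxy)-5-[2-(benzyloxy)benzyl]benzyl}phenyl]acetate (arm–CO2Me) | COC(=O)Cc1cc(Cc2cc(Cc3ccccc3OCc3ccccc3)ccc2OCc2ccccc2)ccc1OCc1ccccc1 | intermediate
19 | lithium dibromoenolate of the arm dibromomethyl ketone | [Li]OC(=C(Br)Br)Cc1cc(Cc2cc(Cc3ccccc3OCc3ccccc3)ccc2OCc2ccccc2)ccc1OCc1ccccc1 | intermediate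
20 | lithium ynolate arm–C≡C–OLi | [Li]OC#CCc1cc(Cc2cc(Cc3ccccc3OCc3ccccc3)ccc2OCc2ccccc2)ccc1OCc1ccccc1 | intermediate
21 | triisopropylsilyl ynol ether arm–C≡C–OSi(i-Pr)3 | CC(C)[Si](OC#CCc1cc(Cc2cc(Cc3ccccc3OCc3ccccc3)ccc2OCc2ccccc2)ccc1OCc1ccccc1)(C(C)C)C(C)C | intermediate
22 | vinylketene 2-(BnO-benzyl)-3-ethoxybuta-1,3-dien-1-one | O=C=C(Cc1ccccc1OCc1ccccc1)C(OCC)=C | intermediate
23 | 4-vinylcyclobutenone: 2-(arm)-4-(BnO-benzyl)-4-(1-ethoxyvinyl)-3-(triisopropylsilyloxy)cyclobut-2-en-1-one (racemic) | O=C1C(Cc2cc(Cc3cc(Cc4ccccc4OCc4ccccc4)ccc3OCc3ccccc3)ccc2OCc2ccccc2)=C(O[Si](C(C)C)(C(C)C)C(C)C)C1(Cc1ccccc1OCc1ccccc1)C(OCC)=C | intermediate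
24 | dienylketene 2-(arm)-4-(BnO-benzyl)-5-ethoxy-3-(triisopropylsilyloxy)hexa-1,3,5-trien-1-one | O=C=C(Cc1cc(Cc2cc(Cc3ccccc3OCc3ccccc3)ccc2OCc2ccccc2)ccc1OCc1ccccc1)C(O[Si](C(C)C)(C(C)C)C(C)C)=C(Cc1ccccc1OCc1ccccc1)C(OCC)=C | intermediate
25 | 2-(arm)-4-(BnO-benzyl)-5-ethoxy-3-(triisopropylsilyloxy)cyclohexa-2,4-dien-1-one | O=C1CC(OCC)=C(Cc2ccccc2OCc2ccccc2)C(O[Si](C(C)C)(C(C)C)C(C)C)=C1Cc1cc(Cc2cc(Cc3ccccc3OCc3ccccc3)ccc2OCc2ccccc2)ccc1OCc1ccccc1 | intermediate
26 | 2-(arm)-4-(BnO-benzyl)-5-ethoxy-3-(triisopropylsilyloxy)phenol (OH = future O1, ring H = future C4a) | Oc1cc(OCC)c(Cc2ccccc2OCc2ccccc2)c(O[Si](C(C)C)(C(C)C)C(C)C)c1Cc1cc(Cc2cc(Cc3ccccc3OCc3ccccc3)ccc2OCc2ccccc2)ccc1OCc1ccccc1 | intermediate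
27 | ethyl (3R)-3-hydroxy-3-phenylpropanoate | CCOC(=O)C[C@@H](O)c1ccccc1 | starting material
28 | ethyl (3S)-3-[2-(arm)-4-(BnO-benzyl)-5-ethoxy-3-(triisopropylsilyloxy)phenoxy]-3-phenylpropanoate | CCOC(=O)C[C@H](Oc1cc(OCC)c(Cc2ccccc2OCc2ccccc2)c(O[Si](C(C)C)(C(C)C)C(C)C)c1Cc1cc(Cc2cc(Cc3ccccc3OCc3ccccc3)ccc2OCc2ccccc2)ccc1OCc1ccccc1)c1ccccc1 | intermediate
29 | (3S)-3-[2-(arm)-4-(BnO-benzyl)-5-ethoxy-3-(triisopropylsilyloxy)phenoxy]-3-phenylpropanoic acid | OC(=O)C[C@H](Oc1cc(OCC)c(Cc2ccccc2OCc2ccccc2)c(O[Si](C(C)C)(C(C)C)C(C)C)c1Cc1cc(Cc2cc(Cc3ccccc3OCc3ccccc3)ccc2OCc2ccccc2)ccc1OCc1ccccc1)c1ccccc1 | intermediate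
30 | mixed trifluoroacetic anhydride of acid 29 | O=C(OC(=O)C(F)(F)F)C[C@H](Oc1cc(OCC)c(Cc2ccccc2OCc2ccccc2)c(O[Si](C(C)C)(C(C)C)C(C)C)c1Cc1cc(Cc2cc(Cc3ccccc3OCc3ccccc3)ccc2OCc2ccccc2)ccc1OCc1ccccc1)c1ccccc1 | intermediate
31 | (2S)-8-(arm)-6-(BnO-benzyl)-5-ethoxy-2-phenyl-7-(triisopropylsilyloxy)chroman-4-one | O=C1C[C@@H](c2ccccc2)Oc2c(Cc3cc(Cc4cc(Cc5ccccc5OCc5ccccc5)ccc4OCc4ccccc4)ccc3OCc3ccccc3)c(O[Si](C(C)C)(C(C)C)C(C)C)c(Cc3ccccc3OCc3ccccc3)c(OCC)c21 | intermediate
32 | (2S)-8-(arm)-6-(BnO-benzyl)-5-ethoxy-7-hydroxy-2-phenylchroman-4-one | O=C1C[C@@H](c2ccccc2)Oc2c(Cc3cc(Cc4cc(Cc5ccccc5OCc5ccccc5)ccc4OCc4ccccc4)ccc3OCc3ccccc3)c(O)c(Cc3ccccc3OCc3ccccc3)c(OCC)c21 | intermediate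
33 | sarmentosumin A, (2S)-5,7-dihydroxy-6-(2-hydroxybenzyl)-8-{2-hydroxy-5-[2-hydroxy-5-(2-hydroxybenzyl)benzyl]benzyl}-2-phenylchroman-4-one | O=C1C[C@@H](c2ccccc2)Oc2c(Cc3cc(Cc4cc(Cc5ccccc5O)ccc4O)ccc3O)c(O)c(Cc3ccccc3O)c(O)c21 | target

**Step count**
Total: 18 steps. Longest linear sequence: 12 steps (8 → 9 → 11 → 12 → 13 → 18 → 21 → 26 → 28 → 29 → 31 → 32 → 33).

**Steps most likely to fail**

Step 13. The donor-stabilised 3-ethoxycyclobutenone may open too slowly, so that at the temperature it needs the siloxyalkyne rearranges or the ketene is consumed by acylation of the product phenol. The fallback generates the same vinylketene 22 irreversibly at room temperature by a photochemical Wolff rearrangement. It sets out from bromide 2 and siloxyalkyne 21 and returns at phenol 26. Alkylation of the lithium enolate of N-methoxy-N-methylacetamide (LDA, THF, −78 °C) with 2 should give 3-[2-(benzyloxy)phenyl]-N-methoxy-N-methylpropanamide F1. Addition of 1-ethoxyvinyllithium (ethyl vinyl ether, t-BuLi) should give 5-[2-(benzyloxy)phenyl]-2-ethoxypent-1-en-3-one F2. Trifluoroacetylation of its lithium enolate (LiHMDS, CF3CO2CH2CF3) should give 4-(BnO-benzyl)-2-ethoxy-6,6,6-trifluorohex-1-ene-3,5-dione F3, and detrifluoroacetylative diazo transfer (MsN3, Et3N, aqueous MeCN) should give 5-[2-(benzyloxy)phenyl]-4-diazo-2-ethoxypent-1-en-3-one F4. Irradiation of F4 with 21 in CH2Cl2 at rt, followed by warming in toluene, should pass through 22–25 to 26.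

Step 14. Loss of the activated β-oxyphosphonium by E1cB elimination (cinnamate formation) or partial ionisation at the benzylic carbon may outrun the SN2 displacement, lowering yield or enantiomeric purity. The fallback sets C2 by a catalytic asymmetric C–C bond formation instead. It sets out from phenol 26 and returns at flavanone 31. Magnesium-mediated ortho-formylation (MgCl2, Et3N, paraformaldehyde, MeCN, reflux) at C4a should give 3-(arm)-5-(BnO-benzyl)-6-ethoxy-2-hydroxy-4-(triisopropylsilyloxy)benzaldehyde F5. Ethynylmagnesium bromide (excess, THF, 0 °C) should give the propargylic alcohol 1-[3-(arm)-5-(BnO-benzyl)-6-ethoxy-2-hydroxy-4-(triisopropylsilyloxy)phenyl]prop-2-yn-1-ol F6. MnO2 (CH2Cl2) should give the ynone 1-[3-(arm)-5-(BnO-benzyl)-6-ethoxy-2-hydroxy-4-(triisopropylsilyloxy)phenyl]prop-2-yn-1-one F7. Amine-mediated 6-endo cyclisation (Et2NH, EtOH) should give the chromone 8-(arm)-6-(BnO-benzyl)-5-ethoxy-7-(triisopropylsilyloxy)-4H-chromen-4-one F8. Rhodium-catalysed asymmetric 1,4-addition of phenylboronic acid ([Rh(OH)(cod)]2, an electron-poor atropisomeric bisphosphine of the MeO-BIPHEP type in the antipode that delivers the 2S product, toluene/H2O, rt, no added base) should give 31.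

Step 12. Dibromomethyllithium or the amide base may deprotonate the acidic arylacetate α-position instead of adding to the carbonyl, and the excess alkyllithium may lithiate the benzyl ethers on warming. The fallback makes the ynolate by oxidation of an acetylide, with no ester enolisation possible. It sets out from ester 18 and returns at ynolate 20, which is silylated to 21 as in step 12. DIBAL-H (CH2Cl2, −78 °C) should give the aldehyde 2-[2-(benzyloxy)-5-{2-(benzyloxy)-5-[2-(benzyloxy)benzyl]benzyl}phenyl]acetaldehyde F9. Corey–Fuchs olefination (CBr4, PPh3, CH2Cl2, 0 °C) should give the dibromoalkene 1-(benzyloxy)-4-{2-(benzyloxy)-5-[2-(benzyloxy)benzyl]benzyl}-2-(3,3-dibromoprop-2-en-1-yl)benzene F10. n-BuLi (2 equiv, THF, −78 °C) should give the lithium acetylide arm–C≡C–Li F11, and lithium tert-butyl peroxide (−78 → 0 °C) should transfer oxygen to give 20.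

Further compounds
F1 | step 13 | 3-[2-(benzyloxy)phenyl]-N-methoxy-N-methylpropanamide | CON(C)C(=O)CCc1ccccc1OCc1ccccc1
F2 | step 13 | 5-[2-(benzyloxy)phenyl]-2-ethoxypent-1-en-3-one | C=C(OCC)C(=O)CCc1ccccc1OCc1ccccc1
F3 | step 13 | 4-(BnO-benzyl)-2-ethoxy-6,6,6-trifluorohex-1-ene-3,5-dione | C=C(OCC)C(=O)C(Cc1ccccc1OCc1ccccc1)C(=O)C(F)(F)F
F4 | step 13 | 5-[2-(benzyloxy)phenyl]-4-diazo-2-ethoxypent-1-en-3-one | C=C(OCC)C(=O)C(=[N+]=[N-])Cc1ccccc1OCc1ccccc1
F5 | step 14 | 3-(arm)-5-(BnO-benzyl)-6-ethoxy-2-hydroxy-4-(triisopropylsilyloxy)benzaldehyde | O=Cc1c(O)c(Cc2cc(Cc3cc(Cc4ccccc4OCc4ccccc4)ccc3OCc3ccccc3)ccc2OCc2ccccc2)c(O[Si](C(C)C)(C(C)C)C(C)C)c(Cc2ccccc2OCc2ccccc2)c1OCC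
F6 | step 14 | 1-[3-(arm)-5-(BnO-benzyl)-6-ethoxy-2-hydroxy-4-(triisopropylsilyloxy)phenyl]prop-2-yn-1-ol (racemic) | C#CC(O)c1c(O)c(Cc2cc(Cc3cc(Cc4ccccc4OCc4ccccc4)ccc3OCc3ccccc3)ccc2OCc2ccccc2)c(O[Si](C(C)C)(C(C)C)C(C)C)c(Cc2ccccc2OCc2ccccc2)c1OCC
F7 | step 14 | 1-[3-(arm)-5-(BnO-benzyl)-6-ethoxy-2-hydroxy-4-(triisopropylsilyloxy)phenyl]prop-2-yn-1-one | C#CC(=O)c1c(O)c(Cc2cc(Cc3cc(Cc4ccccc4OCc4ccccc4)ccc3OCc3ccccc3)ccc2OCc2ccccc2)c(O[Si](C(C)C)(C(C)C)C(C)C)c(Cc2ccccc2OCc2ccccc2)c1OCC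
F8 | step 14 | 8-(arm)-6-(BnO-benzyl)-5-ethoxy-7-(triisopropylsilyloxy)-4H-chromen-4-one | O=c1ccoc2c(Cc3cc(Cc4cc(Cc5ccccc5OCc5ccccc5)ccc4OCc4ccccc4)ccc3OCc3ccccc3)c(O[Si](C(C)C)(C(C)C)C(C)C)c(Cc3ccccc3OCc3ccccc3)c(OCC)c12
F9 | step 12 | 2-[2-(benzyloxy)-5-{2-(benzyloxy)-5-[2-(benzyloxy)benzyl]benzyl}phenyl]acetaldehyde | O=CCc1cc(Cc2cc(Cc3ccccc3OCc3ccccc3)ccc2OCc2ccccc2)ccc1OCc1ccccc1
F10 | step 12 | 1-(benzyloxy)-4-{2-(benzyloxy)-5-[2-(benzyloxy)benzyl]benzyl}-2-(3,3-dibromoprop-2-en-1-yl)benzene | BrC(Br)=CCc1cc(Cc2cc(Cc3ccccc3OCc3ccccc3)ccc2OCc2ccccc2)ccc1OCc1ccccc1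
F11 | step 12 | lithium acetylide arm–C≡C–Li | [Li]C#CCc1cc(Cc2cc(Cc3ccccc3OCc3ccccc3)ccc2OCc2ccccc2)ccc1OCc1ccccc1
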